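## The problem

The target is a germacranolide: a ten-membered carbocycle (C1–C10, germacrane numbering, C14 on C10, C15 on C4) fused across C6–C7 to a butenolide. The butenolide double bond is the tetrasubstituted C7=C11, its carbonyl C12 is closed onto the oxygen of C6, and C11 carries a free hydroxymethyl group (C13). The ring also bears two trisubstituted trans-epoxides (C1–C10 and C4–C5) and an (E)-2-methylbut-2-enoate (tiglate) on C8; the six stereocentres are 1R, 4R, 5R, 6S, 8S and 10R. The central task is to close the strained ten-membered ring and at the same time place the contiguous triad C4–C5–C6. The quaternary C4 can direct C5, and C5 can direct C6. C8 has no stereogenic neighbour and must be set on its own. C1 and C10 are remote from everything and can only be controlled by the conformation of the finished ring. Several groups limit the reagents that may be used: both epoxides open transannularly under acid, the C6–H of the butenolide is acidic (epimerisation, elimination, retro-aldol under base), the tiglate must be neither cleaved nor deconjugated, and the C13 alcohol is allylic. The feature that opens the route is that C6 is the γ-carbon of the butenolide and therefore the nucleophilic terminus of the corresponding 2-silyloxyfuran. C5 is a carbinol-level carbon next to the fully substituted C4, so a C5 aldehyde with chlorine on C4 cannot enolise, is biased by the Cornforth dipole arrangement, and gives a chlorohydrin that is a latent 4,5-epoxide.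

## Retrosynthesis

**End game (27 ⇐ 26 ⇐ 25 ⇐ 24).** The silyl ether O–Si bond of 26, the two C–O bonds of the 1,10-epoxide of 26 and the O–C4 bond of the 4,5-epoxide of 25 are cut in turn. The outer epoxide goes first because its two centres can only be set by peripheral attack on the finished ring. The inner epoxide is traced to the chlorohydrin 24 and not to a 4(5)-alkene, because chlorine on C4 is what makes the ring-closing partner non-enolisable and stereodirecting. The forward reactions must close the epoxide with inversion at a tertiary carbon without disturbing C6–H, then epoxidise one face of the only electron-rich alkene.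

**Key disconnection (24 ⇐ 23).** The C5–C6 bond is cut. It is the one ring bond flanked by latent polarity on both sides: the γ-carbon of a butenolide and a carbinol carbon. It also joins the two stereocentres that would be hardest to install on a preformed, flexible ring. Closures at C8–C9 or C1–C10 would leave the C4–C6 triad to be built afterwards. The cut turns a bicycle with three contiguous stereocentres into the open chain 23 with two isolated ones (C4 and C8). The forward reaction must favour ring closure over oligomerisation, the 4,5-anti relationship (Cornforth) and the 5,6-syn relationship.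

**Setting C4 (23 ⇐ 22 ⇐ 21 ⇐ 20 ⇐ 19).** The furan O–Si bond is cut to give butenolide aldehyde 22. The aldehyde is traced through the C5–C16 bond of chlorodiol 21 (C16 is a one-carbon handle that is later excised), the C4–Cl bond to epoxy alcohol 20, and the oxirane to allylic alcohol 19. A tertiary α-chloro aldehyde is not reliably available by direct asymmetric chlorination. Taking it from a Sharpless epoxide puts C4 under reagent control, at the price of one sacrificial carbon. Placing this sequence late keeps the tertiary chloride away from every strongly basic step. The forward reactions must open the epoxide at the tertiary carbon with inversion and cleave the diol without epimerisation, which the quaternary α-carbon guarantees.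

**Butenolide and ester (19 ⇐ 18 ⇐ 16 + 17; 16 ⇐ 15 ⇐ 10 + 14).** The acyl C–O bond of the tiglate is cut (acid chloride 17), then the C7=C11 double bond and the C12–O ester bond of the lactone. An intramolecular Horner–Wadsworth–Emmons reaction is the most dependable way to a tetrasubstituted butenolide. Acylating the C6 oxygen first decides which oxygen ends up in the lactone. The phosphonate 14 (from 11 and 12) brings C13 with its oxygen, so the butenolide α-carbon never has to be functionalised. The heterocycle is thereby reduced to the acyclic dihydroxy ketone 10 with a single stereocentre. The forward reactions must acylate the primary hydroxyl selectively and olefinate without epimerising C8.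

**Fragment union (10 ⇐ 9 ⇐ 7 + 4; 7 ⇐ 5 + 6; 4 ⇐ 3 ⇐ 2 ⇐ 1).** The C8–C9 bond is cut. It is the only sp3–sp3 bond between the terpenoid chain and the C6–C7–C8 unit, C9 is allylic (a good electrophile) and C8 is α to a ketone (a nucleophile). The protected dihydroxy ketone 5, as its hydrazone 7 with auxiliary 6, delivers C6, C7 and C8 with both oxygens and with auxiliary control at C8. Bromide 4 comes from geraniol 1, which supplies C1–C5, C9, C10, C14 and C15 with both alkene geometries already in place. The forward alkylation needs high facial selectivity and an electrophile that reacts without allylic transposition.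

## Roads not taken

**Alternative 1:** ring closure at C1–C10 by a sulfonium ylide. The cut removes the C1–C10 bond and the O–C1 bond together. In the forward sense the open-chain sulfonium salt A1 would be deprotonated at C1 by a strong amide base, the ylide would add to the C10 methyl ketone, and the betaine would close to the 1,10-epoxide, giving the bis-epoxide A2 in one operation.
- Merits: ring and outer epoxide are formed together, no late peracid step is needed, and no Lewis acid comes near the C8 oxygen. In these respects it is at least as economical after the key step as the chosen plan.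
- Weak points: the ylide must be generated beside a butenolide C6–H of comparable or higher acidity and a methyl ketone that is enolisable on both sides, so proton transfer can quench it. A short-lived, unstabilised ylide must then find a ketone ten atoms away. The C1/C10 configuration and the trans geometry would be decided in an acyclic transition state with no ring conformation to help. The C4–C6 triad must be built beforehand by separate steps.
- Comparison: the chosen plan offers partners that cannot enolise or exchange protons (23), a reaction class with a known stereochemical model, and creation of C5 and C6 in the ring-forming step itself.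

**Alternative 2:** boronate fragmentation of a bicyclic precursor. The cut reconnects C5 to C10, so the ten-membered ring is hidden in the decalin mesylate A3. Hydroboration of its tetrasubstituted 4(5)-alkene and base-induced fragmentation would expel the C1 sulfonate and give the (E,E)-cyclodecadiene A4.
- Merits: the ring is not closed but released, so no high dilution is needed, and both alkene geometries follow from the antiperiplanar fragmentation. For the certainty of obtaining the ten-membered ring this road is better than the chosen one.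
- Weak points: hydroboration of a hindered tetrasubstituted alkene next to the C6 ether is slow and its face selectivity uncertain. A3 needs four stereocentres on a decalin, two of which are destroyed. A4 still lacks the butenolide, both epoxides and the tiglate, and the butenolide would have to be annulated onto a ten-membered 1(10),4-diene that is prone to Cope rearrangement and transannular cyclisation.
- Comparison: the chosen plan accepts the risk of a true macrocyclisation but arrives at 24 with the lactone, the C8 ester and the C4–C6 triad in place, three steps from the target.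

**Alternative 3:** Payne rearrangement driven by lactonisation. The cuts are the O–C5 bond of the inner epoxide and the O–C12 bond of the lactone. A hydride base would ionise the C4 tertiary alcohol of the ten-membered hydroxy epoxy ester A5. The alkoxide would open the cis 5,6-epoxide at C5 with inversion, and the liberated C6 alkoxide would close onto the methyl ester to give A6, the silyl ether of the target.
- Merits: C5 is set stereospecifically and C6 is carried over unchanged, lactonisation makes the rearrangement irreversible, and no chlorine or Lewis acid is involved. For the reliability of the C4–C6 relationship this road is better than a diastereoselective aldol.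
- Weak points: it does not form the ten-membered ring at all. A5, with a cis-epoxide, a (Z)-tetrasubstituted enoate, the outer epoxide and the tiglate, must first be assembled on a medium ring by other means. The alkoxides generated can also attack the tiglate.
- Comparison: the chosen plan solves ring closure and the C5/C6 centres in one step, and pays for it by relying on selectivity rather than stereospecificity.

Key step: step 17

Assumption: the SAMP auxiliary is taken to induce the (S)-configuration at the alkylated carbon of the dioxanone, as it does with simple alkyl halides; if the allylic bromide gave the opposite sense, the enantiomeric auxiliary (RAMP) would be used.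

Step 1
Reactants: 1 geraniol
Product: 2 1-({[(2E)-3,7-dimethylocta-2,6-dien-1-yl]oxy}methyl)-4-methoxybenzene (geranyl 4-methoxybenzyl ether)
Conditions: NaH, 4-methoxybenzyl chloride, Bu4NI (cat.), THF/DMF, 0 °C → rt
Reagents that add atoms: 4-methoxybenzyl chloride, COc1ccc(CCl)cc1
Why: Williamson etherification of the primary allylic alkoxide; the ether masks the oxygen that later directs the Sharpless epoxidation and can be removed oxidatively beside silyl ethers and esters.

Step 2
Reactants: 2 geranyl 4-methoxybenzyl ether
Product: 3 (2E,6E)-8-[(4-methoxybenzyl)oxy]-2,6-dimethylocta-2,6-dien-1-ol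
Conditions: SeO2 (cat.), t-BuOOH, salicylic acid (cat.), CH2Cl2, 0 °C → rt
Reagents that add atoms: tert-butyl hydroperoxide, CC(C)(C)OO
Why: Riley-type allylic oxidation (ene reaction, then [2,3]-shift) is selective for the (E)-methyl group of the terminal trisubstituted alkene, while the alkene next to the ether oxygen is deactivated; this makes C9 functional and fixes the (E)-geometry of the future C1=C10 bond.

Step 3
Reactants: 3 (2E,6E)-8-[(4-methoxybenzyl)oxy]-2,6-dimethylocta-2,6-dien-1-ol
Product: 4 1-({[(2E,6E)-8-bromo-3,7-dimethylocta-2,6-dien-1-yl]oxy}methyl)-4-methoxybenzene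
Conditions: CBr4, PPh3, CH2Cl2, 0 °C
Reagents that add atoms: carbon tetrabromide, BrC(Br)(Br)Br
Why: Appel bromination of a primary allylic alcohol under neutral conditions, which should proceed without allylic transposition or loss of alkene geometry.

Step 4
Reactants: 5 2,2-dimethyl-1,3-dioxan-5-one; 6 (S)-1-amino-2-(methoxymethyl)pyrrolidine (SAMP)
Product: 7 (2S)-N-(2,2-dimethyl-1,3-dioxan-5-ylidene)-2-(methoxymethyl)pyrrolidin-1-amine
Conditions: benzene, reflux, Dean–Stark trap
Reagents that add atoms: none
Why: Hydrazone condensation with azeotropic removal of water; the auxiliary turns the symmetrical ketone into a substrate for face-selective alkylation.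

Step 5
Reactants: 7 SAMP hydrazone of the dioxanone; 4 allylic bromide
Product: 9 (4S)-4-{(2E,6E)-8-[(4-methoxybenzyl)oxy]-2,6-dimethylocta-2,6-dien-1-yl}-2,2-dimethyl-1,3-dioxan-5-one, via alkylated hydrazone 8 (not isolated)
Conditions: t-BuLi, THF, −78 °C; then 4, −100 °C → rt; then sat. aq. oxalic acid, Et2O, rt
Reagents that add atoms: water, O
Why: Enders SAMP-hydrazone alkylation: the lithium azaenolate, held by chelation to the methoxymethyl group, is alkylated on its open face by the allylic bromide, which forms the C8–C9 bond and sets C8 as (S). Two-phase oxalic acid hydrolysis releases the ketone without cleaving the acetonide or racemising the α-centre.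

Step 6
Reactants: 9 alkylated dioxanone
Product: 10 (3S,5E,9E)-1,3-dihydroxy-11-[(4-methoxybenzyl)oxy]-5,9-dimethylundeca-5,9-dien-2-one
Conditions: AcOH/THF/H2O, 40 °C
Reagents that add atoms: none
Why: Mild acid-catalysed acetonide hydrolysis; the allylic 4-methoxybenzyl ether and the alkenes tolerate dilute acetic acid, and C8 should not enolise appreciably under these conditions.

Step 7
Reactants: 11 benzyl 2-(diethoxyphosphoryl)acetate; 12 (chloromethoxy)tri(propan-2-yl)silane
Product: 13 benzyl 2-(diethoxyphosphoryl)-3-[(triisopropylsilyl)oxy]propanoate (racemic)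
Conditions: NaH, THF, 0 °C → rt
Reagents that add atoms: none
Why: C-alkylation of the sodium phosphonoacetate by a reactive α-chloro ether installs C13 already carrying its silyl-protected oxygen; one equivalent of base limits dialkylation.

Step 8
Reactants: 13 benzyl phosphonate ester
Product: 14 2-(diethoxyphosphoryl)-3-[(triisopropylsilyl)oxy]propanoic acid (racemic)
Conditions: H2 (1 atm), Pd/C, EtOAc, rt
Reagents that add atoms: none
Why: Hydrogenolysis of the benzyl ester under neutral conditions leaves the silyl ether and the phosphonate esters intact and avoids a basic hydrolysis that would invite β-elimination.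

Step 9
Reactants: 10 dihydroxy ketone; 14 phosphono acid
Product: 15 (3S,5E,9E)-3-hydroxy-11-[(4-methoxybenzyl)oxy]-5,9-dimethyl-2-oxoundeca-5,9-dien-1-yl 2-(diethoxyphosphoryl)-3-[(triisopropylsilyl)oxy]propanoate (both epimers at the phosphonate carbon)
Conditions: DCC, DMAP (cat.), CH2Cl2, −20 °C
Reagents that add atoms: none
Why: Steglich esterification; the unhindered primary C6 hydroxyl should react ahead of the secondary C8 hydroxyl at low temperature, which decides that the later lactone closes on O–C6.

Step 10
Reactants: 15 keto phosphonate ester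
Product: 16 4-{(1S,3E,7E)-1-hydroxy-9-[(4-methoxybenzyl)oxy]-3,7-dimethylnona-3,7-dien-1-yl}-3-{[(triisopropylsilyl)oxy]methyl}furan-2(5H)-one
Conditions: LiCl, i-Pr2NEt, MeCN, 0 °C → rt
Reagents that add atoms: none
Why: Intramolecular Horner–Wadsworth–Emmons reaction under Masamune–Roush conditions closes the five-membered lactone and creates the tetrasubstituted C7=C11 bond; the doubly α-oxygenated ketone is a reactive acceptor. The weak amine base should neither epimerise C8 nor let β-elimination of the silyloxy group outrun the five-ring closure.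

Step 11
Reactants: 16 butenolide alcohol; 17 (2E)-2-methylbut-2-enoyl chloride (tigloyl chloride)
Product: 18 (1S,3E,7E)-9-[(4-methoxybenzyl)oxy]-3,7-dimethyl-1-(5-oxo-4-{[(triisopropylsilyl)oxy]methyl}-2,5-dihydrofuran-3-yl)nona-3,7-dien-1-yl (2E)-2-methylbut-2-enoate
Conditions: pyridine, DMAP (cat.), CH2Cl2, 0 °C → rt
Reagents that add atoms: none
Why: Acylation of the secondary C8 alcohol with nucleophilic catalysis; no bond to C8 is broken, so the (S)-configuration is retained, and the (E)-ester is the thermodynamically stable isomer.

Step 12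
Reactants: 18 tiglate
Product: 19 (1S,3E,7E)-9-hydroxy-3,7-dimethyl-1-(5-oxo-4-{[(triisopropylsilyl)oxy]methyl}-2,5-dihydrofuran-3-yl)nona-3,7-dien-1-yl (2E)-2-methylbut-2-enoate
Conditions: DDQ, CH2Cl2/pH 7 buffer, 0 °C
Reagents that add atoms: none
Why: Oxidative cleavage of the 4-methoxybenzyl ether (hydride abstraction, then hydrolysis); the silyl ether, both esters and the trisubstituted alkenes are inert under buffered conditions.

Step 13
Reactants: 19 allylic alcohol
Product: 20 (1S,3E)-6-[(2R,3R)-3-(hydroxymethyl)-2-methyloxiran-2-yl]-3-methyl-1-(5-oxo-4-{[(triisopropylsilyl)oxy]methyl}-2,5-dihydrofuran-3-yl)hex-3-en-1-yl (2E)-2-methylbut-2-enoate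
Conditions: Ti(OiPr)4 (cat.), D-(−)-diethyl tartrate (cat.), t-BuOOH, 4 Å MS, CH2Cl2, −20 °C
Reagents that add atoms: tert-butyl hydroperoxide, CC(C)(C)OO
Why: Sharpless asymmetric epoxidation of the (E)-trisubstituted allylic alcohol; with D-(−)-tartrate the oxygen is delivered to the face that gives the (R,R)-epoxy alcohol, as with geraniol, under reagent control that overrides the remote C8 centre. The isolated C1=C10 alkene and the electron-poor alkenes are not epoxidised.

Step 14
Reactants: 20 epoxy alcohol
Product: 21 (1S,3E,7S,8R)-7-chloro-8,9-dihydroxy-3,7-dimethyl-1-(5-oxo-4-{[(triisopropylsilyl)oxy]methyl}-2,5-dihydrofuran-3-yl)non-3-en-1-yl (2E)-2-methylbut-2-enoate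
Conditions: ClTi(OiPr)3, benzene, 0 °C → rt; aq. tartaric acid work-up
Reagents that add atoms: chlorotitanium triisopropoxide, CC(C)O[Ti](Cl)(OC(C)C)OC(C)C
Why: Chelation-assisted opening of a 2,3-epoxy alcohol: titanium bound to the primary alkoxide and the oxirane oxygen delivers chloride to the distal tertiary carbon (C4), which is also the electronically favoured site, with inversion to the (4S)-chloride. Any C4 epimer from ion-pair leakage is a diastereomer of 21 and can be removed before the neighbouring carbinol centre is sacrificed.

Step 15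
Reactants: 21 chlorodiol
Product: 22 (1S,3E,7S)-7-chloro-3,7-dimethyl-8-oxo-1-(5-oxo-4-{[(triisopropylsilyl)oxy]methyl}-2,5-dihydrofuran-3-yl)oct-3-en-1-yl (2E)-2-methylbut-2-enoate
Conditions: NaIO4, THF/pH 7 buffer, 0 °C
Reagents that add atoms: none
Why: Malaprade glycol cleavage removes the sacrificial carbon as formaldehyde and turns C5 into the aldehyde; the α-carbon is quaternary, so the (4S)-chloride cannot epimerise.

Step 16
Reactants: 22 butenolide aldehyde
Product: 23 (1S,3E,7S)-7-chloro-3,7-dimethyl-8-oxo-1-(5-[(triisopropylsilyl)oxy]-4-{[(triisopropylsilyl)oxy]methyl}furan-3-yl)oct-3-en-1-yl (2E)-2-methylbut-2-enoate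
Conditions: TIPSOTf, Et3N, CH2Cl2, −78 → 0 °C, dilute; NaHCO3 work-up
Reagents that add atoms: triisopropylsilyl trifluoromethanesulfonate, CC(C)[Si](OS(=O)(=O)C(F)(F)F)(C(C)C)C(C)C
Why: Soft enolisation: O-silylation of the lactone carbonyl and deprotonation at C6 give the aromatic 2-silyloxyfuran. The aldehyde has no α-hydrogen and cannot be enolised, and a bulky silyl triflate in excess amine at low temperature is a poor aldol promoter, so 23 should be isolable.

Step 17
Reactants: 23 silyloxyfuran aldehyde
Product: 24 (4S,6E,10S,11R,11aS)-10-chloro-11-hydroxy-6,10-dimethyl-2-oxo-3-{[(triisopropylsilyl)oxy]methyl}-2,4,5,8,9,10,11,11a-octahydrocyclodeca[b]furan-4-yl (2E)-2-methylbut-2-enoate (germacrane numbering: 4S-chloro, 5R-hydroxy, 6S, 8S, 1(10)E)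
Conditions: BF3·OEt2, CH2Cl2, −78 °C, slow addition of 23 to a final concentration of about 1 mM; then aq. NaHCO3
Reagents that add atoms: none
Why: This is an intramolecular vinylogous Mukaiyama aldol reaction: BF3 binds the C5 aldehyde, the furan attacks through C6 (the only free nucleophilic position, since C11 is fully substituted), and loss of the silyl group from the silyloxyfuranium ion restores the butenolide. The closest known reaction type is the Lewis acid-mediated addition of 2-silyloxyfurans to aldehydes, including Cornforth-controlled additions to α-chloro aldehydes and intramolecular variants for smaller rings. The ten-membered carbocycle closes in a 10-exo-trig mode at the aldehyde carbon, and the (E)-C1=C10 alkene and the planar furan remove part of the transannular strain that slows medium-ring closure. C5 is controlled by the quaternary C4: with the C4–Cl and C=O dipoles opposed (Cornforth arrangement) the nucleophile passes the methyl group and not the C3 methylene, which gives the 4,5-anti chlorohydrin (5R). C6 is controlled by the open antiperiplanar transition state favoured by BF3, whose syn preference places the lactone oxygen and the new hydroxyl on the same side of the C5–C6 bond (6S); C8 exerts no direct control, and the (8S) ester has to be accommodated by the ring as the 6,8-cis arrangement. The step needs intramolecular over intermolecular attack, which slow addition at high dilution and partners that cannot enolise or self-condense should secure, and chemoselective activation of the aldehyde beside the tiglate, for which low temperature and an excess of BF3 are used.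

Step 18
Reactants: 24 macrocyclic chlorohydrin
Product: 25 (1(10)E,4R,5R,6S,8S)-4,5-epoxy-8-[(2E)-2-methylbut-2-enoyloxy]-13-[(triisopropylsilyl)oxy]germacra-1(10),7(11)-dien-12,6-olide
Conditions: Cs2CO3, MeCN, 0 °C → rt
Reagents that add atoms: none
Why: Intramolecular Williamson closure of the anti chlorohydrin (3-exo-tet): the C5 alkoxide displaces chloride at C4 with inversion, which converts (4S) into (4R) and gives the trans 4,5-epoxide. Closure onto a tertiary chloride is helped by the geminal substitution, and a weak heterogeneous base is chosen to spare the C6–H and the tiglate.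

Step 19
Reactants: 25 4,5-epoxide
Product: 26 (1R,4R,5R,6S,8S,10R)-1,10:4,5-diepoxy-8-[(2E)-2-methylbut-2-enoyloxy]-13-[(triisopropylsilyl)oxy]germacr-7(11)-en-12,6-olide
Conditions: mCPBA, NaHCO3, CH2Cl2, 0 °C
Reagents that add atoms: 3-chloroperoxybenzoic acid, OOC(=O)c1cccc(Cl)c1
Why: Prilezhaev epoxidation of the only electron-rich alkene; the tiglate and butenolide double bonds are deactivated. In the crossed conformation of the ring the inner face of the (E)-C1=C10 bond is shielded transannularly, so the peracid should add from the periphery and give the (1R,10R) trans-epoxide; the buffer protects the 4,5-epoxide from acid.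

Step 20
Reactants: 26 silyl ether
Product: 27 (1R,4R,5R,6S,8S,10R)-1,10:4,5-diepoxy-13-hydroxy-8-[(2E)-2-methylbut-2-enoyloxy]germacr-7(11)-en-12,6-olide (CNP0111480.1)
Conditions: Bu4NF, AcOH, THF, 0 °C → rt
Reagents that add atoms: none
Why: Fluoride cleavage of the primary silyl ether; buffering with acetic acid keeps the medium near neutral so that the epoxides, the tiglate and the C6–H of the butenolide survive.

**Compound list**

1 | geraniol, (2E)-3,7-dimethylocta-2,6-dien-1-ol | CC(C)=CCC/C(C)=C/CO | starting material
2 | 1-({[(2E)-3,7-dimethylocta-2,6-dien-1-yl]oxy}methyl)-4-methoxybenzene | CC(C)=CCC/C(C)=C/COCc1ccc(OC)cc1 | intermediate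
3 | (2E,6E)-8-[(4-methoxybenzyl)oxy]-2,6-dimethylocta-2,6-dien-1-ol | OC/C(C)=C/CC/C(C)=C/COCc1ccc(OC)cc1 | intermediate
4 | 1-({[(2E,6E)-8-bromo-3,7-dimethylocta-2,6-dien-1-yl]oxy}methyl)-4-methoxybenzene | BrC/C(C)=C/CC/C(C)=C/COCc1ccc(OC)cc1 | intermediate
5 | 2,2-dimethyl-1,3-dioxan-5-one | CC1(C)OCC(=O)CO1 | starting material
6 | (S)-1-amino-2-(methoxymethyl)pyrrolidine (SAMP) | COC[C@@H]1CCCN1N | starting material
7 | (2S)-N-(2,2-dimethyl-1,3-dioxan-5-ylidene)-2-(methoxymethyl)pyrrolidin-1-amine | COC[C@@H]1CCCN1N=C1COC(C)(C)OC1 | intermediate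
8 | (2S)-N-[(4S)-4-{(2E,6E)-8-[(4-methoxybenzyl)oxy]-2,6-dimethylocta-2,6-dien-1-yl}-2,2-dimethyl-1,3-dioxan-5-ylidene]-2-(methoxymethyl)pyrrolidin-1-amine | COC[C@@H]1CCCN1N=C1COC(C)(C)O[C@H]1C/C(C)=C/CC/C(C)=C/COCc1ccc(OC)cc1 | intermediate
9 | (4S)-4-{(2E,6E)-8-[(4-methoxybenzyl)oxy]-2,6-dimethylocta-2,6-dien-1-yl}-2,2-dimethyl-1,3-dioxan-5-one | CC1(C)OCC(=O)[C@H](C/C(C)=C/CC/C(C)=C/COCc2ccc(OC)cc2)O1 | intermediate
10 | (3S,5E,9E)-1,3-dihydroxy-11-[(4-methoxybenzyl)oxy]-5,9-dimethylundeca-5,9-dien-2-one | OCC(=O)[C@@H](O)C/C(C)=C/CC/C(C)=C/COCc1ccc(OC)cc1 | intermediate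
11 | benzyl 2-(diethoxyphosphoryl)acetate | CCOP(=O)(OCC)CC(=O)OCc1ccccc1 | starting material
12 | (chloromethoxy)tri(propan-2-yl)silane | ClCO[Si](C(C)C)(C(C)C)C(C)C | starting material
13 | benzyl 2-(diethoxyphosphoryl)-3-[(triisopropylsilyl)oxy]propanoate (racemic) | CCOP(=O)(OCC)C(CO[Si](C(C)C)(C(C)C)C(C)C)C(=O)OCc1ccccc1 | intermediate
14 | 2-(diethoxyphosphoryl)-3-[(triisopropylsilyl)oxy]propanoic acid (racemic) | CCOP(=O)(OCC)C(CO[Si](C(C)C)(C(C)C)C(C)C)C(=O)O | intermediate
15 | (3S,5E,9E)-3-hydroxy-11-[(4-methoxybenzyl)oxy]-5,9-dimethyl-2-oxoundeca-5,9-dien-1-yl 2-(diethoxyphosphoryl)-3-[(triisopropylsilyl)oxy]propanoate | CCOP(=O)(OCC)C(CO[Si](C(C)C)(C(C)C)C(C)C)C(=O)OCC(=O)[C@@H](O)C/C(C)=C/CC/C(C)=C/COCc1ccc(OC)cc1 | intermediate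
16 | 4-{(1S,3E,7E)-1-hydroxy-9-[(4-methoxybenzyl)oxy]-3,7-dimethylnona-3,7-dien-1-yl}-3-{[(triisopropylsilyl)oxy]methyl}furan-2(5H)-one | O=C1OCC([C@@H](O)C/C(C)=C/CC/C(C)=C/COCc2ccc(OC)cc2)=C1CO[Si](C(C)C)(C(C)C)C(C)C | intermediate
17 | (2E)-2-methylbut-2-enoyl chloride (tigloyl chloride) | C/C=C(\C)C(Cl)=O | starting material
18 | (1S,3E,7E)-9-[(4-methoxybenzyl)oxy]-3,7-dimethyl-1-(5-oxo-4-{[(triisopropylsilyl)oxy]methyl}-2,5-dihydrofuran-3-yl)nona-3,7-dien-1-yl (2E)-2-methylbut-2-enoate | C/C=C(\C)C(=O)O[C@@H](C/C(C)=C/CC/C(C)=C/COCc1ccc(OC)cc1)C1=C(CO[Si](C(C)C)(C(C)C)C(C)C)C(=O)OC1 | intermediate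
19 | (1S,3E,7E)-9-hydroxy-3,7-dimethyl-1-(5-oxo-4-{[(triisopropylsilyl)oxy]methyl}-2,5-dihydrofuran-3-yl)nona-3,7-dien-1-yl (2E)-2-methylbut-2-enoate | C/C=C(\C)C(=O)O[C@@H](C/C(C)=C/CC/C(C)=C/CO)C1=C(CO[Si](C(C)C)(C(C)C)C(C)C)C(=O)OC1 | intermediate
20 | (1S,3E)-6-[(2R,3R)-3-(hydroxymethyl)-2-methyloxiran-2-yl]-3-methyl-1-(5-oxo-4-{[(triisopropylsilyl)oxy]methyl}-2,5-dihydrofuran-3-yl)hex-3-en-1-yl (2E)-2-methylbut-2-enoate | C/C=C(\C)C(=O)O[C@@H](C/C(C)=C/CC[C@@]1(C)O[C@@H]1CO)C1=C(CO[Si](C(C)C)(C(C)C)C(C)C)C(=O)OC1 | intermediate
21 | (1S,3E,7S,8R)-7-chloro-8,9-dihydroxy-3,7-dimethyl-1-(5-oxo-4-{[(triisopropylsilyl)oxy]methyl}-2,5-dihydrofuran-3-yl)non-3-en-1-yl (2E)-2-methylbut-2-enoate | C/C=C(\C)C(=O)O[C@@H](C/C(C)=C/CC[C@](C)(Cl)[C@H](O)CO)C1=C(CO[Si](C(C)C)(C(C)C)C(C)C)C(=O)OC1 | intermediate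
22 | (1S,3E,7S)-7-chloro-3,7-dimethyl-8-oxo-1-(5-oxo-4-{[(triisopropylsilyl)oxy]methyl}-2,5-dihydrofuran-3-yl)oct-3-en-1-yl (2E)-2-methylbut-2-enoate | C/C=C(\C)C(=O)O[C@@H](C/C(C)=C/CC[C@](C)(Cl)C=O)C1=C(CO[Si](C(C)C)(C(C)C)C(C)C)C(=O)OC1 | intermediate
23 | (1S,3E,7S)-7-chloro-3,7-dimethyl-8-oxo-1-(5-[(triisopropylsilyl)oxy]-4-{[(triisopropylsilyl)oxy]methyl}furan-3-yl)oct-3-en-1-yl (2E)-2-methylbut-2-enoate | C/C=C(\C)C(=O)O[C@@H](C/C(C)=C/CC[C@](C)(Cl)C=O)c1c(CO[Si](C(C)C)(C(C)C)C(C)C)c(O[Si](C(C)C)(C(C)C)C(C)C)oc1 | intermediate
24 | (4S,6E,10S,11R,11aS)-10-chloro-11-hydroxy-6,10-dimethyl-2-oxo-3-{[(triisopropylsilyl)oxy]methyl}-2,4,5,8,9,10,11,11a-octahydrocyclodeca[b]furan-4-yl (2E)-2-methylbut-2-enoate | C/C=C(\C)C(=O)O[C@H]1C/C(C)=C/CC[C@](C)(Cl)[C@H](O)[C@H]2OC(=O)C(CO[Si](C(C)C)(C(C)C)C(C)C)=C12 | intermediate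
25 | (1(10)E,4R,5R,6S,8S)-4,5-epoxy-8-[(2E)-2-methylbut-2-enoyloxy]-13-[(triisopropylsilyl)oxy]germacra-1(10),7(11)-dien-12,6-olide | C/C=C(\C)C(=O)O[C@H]1C/C(C)=C/CC[C@@]2(C)O[C@@H]2[C@H]2OC(=O)C(CO[Si](C(C)C)(C(C)C)C(C)C)=C12 | intermediate
26 | (1R,4R,5R,6S,8S,10R)-1,10:4,5-diepoxy-8-[(2E)-2-methylbut-2-enoyloxy]-13-[(triisopropylsilyl)oxy]germacr-7(11)-en-12,6-olide | C/C=C(\C)C(=O)O[C@H]1C[C@@]2(C)O[C@@H]2CC[C@@]2(C)O[C@@H]2[C@H]2OC(=O)C(CO[Si](C(C)C)(C(C)C)C(C)C)=C12 | intermediate
27 | (1R,4R,5R,6S,8S,10R)-1,10:4,5-diepoxy-13-hydroxy-8-[(2E)-2-methylbut-2-enoyloxy]germacr-7(11)-en-12,6-olide (CNP0111480.1) | C/C=C(\C)C(=O)O[C@H]1C[C@@]2(C)O[C@@H]2CC[C@@]2(C)O[C@@H]2[C@H]2OC(=O)C(CO)=C12 | target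

**Step count and risk**

Total step count: 20. Longest linear sequence: 17 steps (geraniol 1 to 27 through steps 1–3, 5, 6 and 9–20).

Step 17 (key step). The most likely failures are intermolecular aldol oligomerisation outrunning the slow ten-membered closure, Lewis acid ionisation of the C8 tiglate (it sits on a carbon attached to an electron-rich furan), and attack on the wrong furan face if the ring cannot accommodate the (8S) ester in the Cornforth/syn transition state. The fallback sets out from butenolide aldehyde 22 and bypasses 23. It is a direct vinylogous aldol of the furanone under a substoichiometric bicyclic guanidine base at high dilution, a reaction known for 2(5H)-furanones and aldehydes. It proceeds through the dienolate in a closed transition state and uses no Lewis acid that could ionise the ester. The aldolate is protonated to 24, or may close onto the C4 chloride in the same flask, so the fallback returns to the route at 24; no new compound is made (F0).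

Step 16. The silyl triflate that forms the silyloxyfuran is also a Lewis acid, so premature and uncontrolled aldol reaction of the free aldehyde (inter- or intramolecular) during silylation is the main danger, followed by hydrolysis of the silyloxyfuran on work-up. The fallback reverses the order so that the aldehyde is unveiled last. It sets out from chlorodiol 21, which is condensed with phenylboronic acid to the cyclic phenylboronate F1. F1 is silylated (TIPSOTf, Et3N) to the silyloxyfuran boronate F2. Buffered aqueous NaIO4 then hydrolyses the boronate and cleaves the diol in one operation, returning to the route at 23.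

Step 14. Partial loss of configuration at the tertiary carbon through an ion pair, a semipinacol hydride shift from the neighbouring carbinol, or titanium-mediated ester exchange at the tiglate or lactone may occur. The fallback replaces nucleophilic epoxide opening by catalyst-controlled electrophilic halogenation and sets out from allylic alcohol 19. Enantioselective bromochlorination (N-bromosuccinimide, ClTi(OiPr)3, chiral tridentate Schiff-base ligand of the appropriate hand) places chloride on the tertiary carbon and bromide on its neighbour by anti addition, giving the bromochloride F3. Cs2CO3 closes the bromohydrin to the terminal chloro epoxide F4, and periodic acid (H5IO6) cleaves the epoxide to the aldehyde, returning to the route at 22.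

Step 18. Competing deprotonation at C6 may cause epimerisation, retro-aldol ring opening or translactonisation, and E2 loss of HCl from the tertiary chloride is also possible. The fallback sets out from 24 and uses halophile assistance in place of base: Ag2O in CH2Cl2 in the dark abstracts chloride while the neighbouring C5 hydroxyl captures C4, and it returns to the route at 25; no new compound is made (F0).

Step 19. Poor facial selectivity may result if more than one ring conformer is populated, and the acid by-product may open the 4,5-epoxide transannularly. The fallback replaces substrate control by reagent control: a Shi epoxidation of 25 with the dioxirane generated from the matched enantiomer of the fructose-derived ketone and KHSO5 at buffered pH, returning to the route at 26; no new compound is made (F0).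

## Further compounds

F0 | step 17 | none | none
F1 | step 16 | (1S,3E,7S)-7-chloro-3-methyl-1-(5-oxo-4-{[(triisopropylsilyl)oxy]methyl}-2,5-dihydrofuran-3-yl)-7-[(4R)-2-phenyl-1,3,2-dioxaborolan-4-yl]oct-3-en-1-yl (2E)-2-methylbut-2-enoate | C/C=C(\C)C(=O)O[C@@H](C/C(C)=C/CC[C@](C)(Cl)[C@H]1COB(c2ccccc2)O1)C1=C(CO[Si](C(C)C)(C(C)C)C(C)C)C(=O)OC1
F2 | step 16 | (1S,3E,7S)-7-chloro-3-methyl-7-[(4R)-2-phenyl-1,3,2-dioxaborolan-4-yl]-1-(5-[(triisopropylsilyl)oxy]-4-{[(triisopropylsilyl)oxy]methyl}furan-3-yl)oct-3-en-1-yl (2E)-2-methylbut-2-enoate | C/C=C(\C)C(=O)O[C@@H](C/C(C)=C/CC[C@](C)(Cl)[C@H]1COB(c2ccccc2)O1)c1c(CO[Si](C(C)C)(C(C)C)C(C)C)c(O[Si](C(C)C)(C(C)C)C(C)C)oc1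
F3 | step 14 | (1S,3E,7S,8R)-8-bromo-7-chloro-9-hydroxy-3,7-dimethyl-1-(5-oxo-4-{[(triisopropylsilyl)oxy]methyl}-2,5-dihydrofuran-3-yl)non-3-en-1-yl (2E)-2-methylbut-2-enoate | C/C=C(\C)C(=O)O[C@@H](C/C(C)=C/CC[C@](C)(Cl)[C@H](Br)CO)C1=C(CO[Si](C(C)C)(C(C)C)C(C)C)C(=O)OC1
F4 | step 14 | (1S,3E,7S)-7-chloro-3-methyl-7-[(2S)-oxiran-2-yl]-1-(5-oxo-4-{[(triisopropylsilyl)oxy]methyl}-2,5-dihydrofuran-3-yl)oct-3-en-1-yl (2E)-2-methylbut-2-enoate | C/C=C(\C)C(=O)O[C@@H](C/C(C)=C/CC[C@](C)(Cl)[C@@H]1CO1)C1=C(CO[Si](C(C)C)(C(C)C)C(C)C)C(=O)OC1
F0 | step 18 | none | none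
F0 | step 19 | none | none
A1 | alternative 1 | diphenyl{3-[(2R,3R)-3-{(2S)-4-({[tert-butyl(dimethyl)silyl]oxy}methyl)-5-oxo-3-[(1S)-3-oxo-1-(triethylsilyloxy)butyl]-2,5-dihydrofuran-2-yl}-2-methyloxiran-2-yl]propyl}sulfonium trifluoromethanesulfonate | CC(=O)C[C@H](O[Si](CC)(CC)CC)C1=C(CO[Si](C)(C)C(C)(C)C)C(=O)O[C@@H]1[C@H]1O[C@]1(C)CCC[S+](c1ccccc1)c1ccccc1.[O-]S(=O)(=O)C(F)(F)F
A2 | alternative 1 | (1R,4R,5R,6S,8S,10R)-13-[(tert-butyldimethylsilyl)oxy]-1,10:4,5-diepoxy-8-[(triethylsilyl)oxy]germacr-7(11)-en-12,6-olide | CC[Si](CC)(CC)O[C@H]1C[C@@]2(C)O[C@@H]2CC[C@@]2(C)O[C@@H]2[C@H]2OC(=O)C(CO[Si](C)(C)C(C)(C)C)=C12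
A3 | alternative 2 | (1S,6R,8S,10S)-8-[(tert-butyldimethylsilyl)oxy]-7,7-(ethylenedioxy)-6-[(4-methoxybenzyl)oxy]-11,12,13-trinoreudesm-4-en-1-yl methanesulfonate | CS(=O)(=O)O[C@H]1CCC(C)=C2[C@@H](OCc3ccc(OC)cc3)C3(OCCO3)[C@@H](O[Si](C)(C)C(C)(C)C)C[C@]12C
A4 | alternative 2 | (1(10)E,4E,6R,8S)-8-[(tert-butyldimethylsilyl)oxy]-7,7-(ethylenedioxy)-6-[(4-methoxybenzyl)oxy]-11,12,13-trinorgermacra-1(10),4-diene | CC(C)(C)[Si](C)(C)O[C@H]1C/C(C)=C/CC/C(C)=C/[C@@H](OCc2ccc(OC)cc2)C13OCCO3
A5 | alternative 3 | methyl (1R,4R,5S,6S,8S,10R,7(11)Z)-13-[(tert-butyldimethylsilyl)oxy]-1,10:5,6-diepoxy-4-hydroxy-8-[(2E)-2-methylbut-2-enoyloxy]germacr-7(11)-en-12-oate | C/C=C(\C)C(=O)O[C@H]1C[C@@]2(C)O[C@@H]2CC[C@@](C)(O)[C@H]2O[C@H]2/C1=C(/CO[Si](C)(C)C(C)(C)C)C(=O)OC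
A6 | alternative 3 | (1R,4R,5R,6S,8S,10R)-13-[(tert-butyldimethylsilyl)oxy]-1,10:4,5-diepoxy-8-[(2E)-2-methylbut-2-enoyloxy]germacr-7(11)-en-12,6-olide | C/C=C(\C)C(=O)O[C@H]1C[C@@]2(C)O[C@@H]2CC[C@@]2(C)O[C@@H]2[C@H]2OC(=O)C(CO[Si](C)(C)C(C)(C)C)=C12
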